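5 questions stand below, on 4 flasks that differ in how the charge goes in, and one quantity answers them.

- the flask that comes out highest in amount of side product, in percent of the starting material charged; "all alike" if 1.5 percentage points covers them all (Saturday's / Friday's / Thursday's / Monday's / all alike)
- amount of side product at the end, in percent of the starting material charged, Saturday's
- amount of side product at the end, in percent of the starting material charged, Friday's
- amount of side product at the end, in percent of the starting material charged, Thursday's
- amount of side product at the end, in percent of the starting material charged, Monday's

in all of them: catalyst 3.4 mM
- summer: starting material 0.10 M; reagent 0.25 M; second substrate 0.050 M; run made earlier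
- spring: starting material 0.067 M; reagent 0.25 M; second substrate 0.050 M; run made earlier
- midnight: starting material 0.15 M; reagent 0.25 M; second substrate 0.050 M; run made earlier
- Saturday's: starting material 0.10 M; reagent 0.250 M (fed, over 15 h); second substrate 0.0500 M; all else is in the flask from the start; the feed brings no volume worth counting; time 25 h
- Friday's: starting material 0.10 M; reagent 0.250 M (in portions, 3, over 15 h); second substrate 0.0500 M; first portion at the start, last at 15 h; time 25 h
- Thursday's: starting material 0.10 M; reagent 0.250 M; second substrate 0.0500 M; everything together at the start; time 25 h
- Monday's: starting material 0.10 M (fed, over 15 h); reagent 0.250 M; second substrate 0.0500 M; all else is in the flask from the start; the feed brings no volume worth counting; time 25 h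

| run | time / h | side product / % | target / % |
|---|---|---|---|
| summer | 1.00 | 6 | 2 |
| summer | 3.00 | 2 | 9 |
| summer | 5.00 | 4 | 19 |
| summer | 8.00 | 13 | 24 |
| summer | 12.0 | 17 | 30 |
| summer | 15.0 | 21 | 35 |
| spring | 1.50 | 0 | 8 |
| spring | 5.00 | 8 | 18 |
| spring | 8.00 | 6 | 25 |
| spring | 15.0 | 20 | 36 |
| spring | 20.0 | 27 | 43 |
| spring | 25.0 | 31 | 48 |
| midnight | 1.50 | 1 | 4 |
| midnight | 5.00 | 11 | 19 |
| midnight | 8.00 | 19 | 22 |
| midnight | 15.0 | 29 | 27 |
| midnight | 20.0 | 43 | 27 |
| midnight | 25.0 | 48 | 32 |

(standard deviation of a reading: 2 percentage points)

- a species is counted by the starting material in it: one side product counts as two
- the analysis behind the earlier runs scatters by 2 percentage points, standard deviation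
- reactions considered so far: starting material + reagent + catalyst -> catalyst + target; second substrate + reagent + catalyst -> catalyst + second product; starting material + target -> side product

Subtract target and side product from the whole and the spring run reads 21.0% of its starting material left after 25.0 h, the midnight run 20.0%, from charges of 0.067 M and 0.15 M. So at equal charges of reagent and catalyst the fraction left in these two runs follows the clock and not the charge, within the scatter, which is pseudo-first-order behaviour. We freeze that, and let the clock tick in proportion to [reagent].

Reckoned before any use, a feed of reagent, steady or in Friday's equal portions, holds [reagent] on average at half its charge while it lasts. Fed starting material arrives on average in the middle of the feed. Either way we count half the feed time as lost. The effective time of Saturday's, Friday's and Monday's is 17.5 h, that is, the run time less half the feed time, while Thursday's keeps the full 25 h.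

The summer run stops at 15.0 h, so we blend spring and midnight by charge, with weight 0.398 on midnight. We then reckon Thursday's at 37.8%. Midway between the readings at 15.0 h and 20.0 h, which is the effective time, we reckon the slow flasks at 28.5%. For the flasks to count as equal, that step in time would have to be worth under 1.5 percentage points. Our reckoning makes it 9.3 points, more than the margin, so we name Thursday's.

The forecast also names Thursday's but, unlike our single figure, keeps the slow flasks apart, with 30% for Saturday's, 32% for Friday's, 38% for Thursday's and 29% for Monday's, on the ground that “Slow reagent addition delays the first step”.

The flasks give 30.3% for Saturday's, 31.6% for Friday's, 38.7% for Thursday's and 28.0% for Monday's, so Thursday's is highest. Thursday's second product stands at 0.00561 M, which took 2.24% of the reagent charged.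

    starting material + reagent + catalyst → catalyst + target (k = 61.0 M⁻² h⁻¹)
    second substrate + reagent + catalyst → catalyst + second product (k = 6.70 M⁻² h⁻¹)
    starting material + target → side product (k = 0.620 M⁻¹ h⁻¹)

With the effective time of 17.5 h, Saturday's, Friday's and Monday's leave 35%, 35% and 36% of their starting material, against 22% on Thursday's. Monday's neighbour takes 0.17 M of starting material with the same 17.5 h. Our blend, carried past the midnight run with weight 1.24, gives 39.0%. That neighbour leaves 35% of its starting material and ends at 38.4% of side product.

Readings and results were generated by integration on assumed constants, noise included.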